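**Plan**
- Retrosynthetic cuts: (i) the furan ring (O1'–C2' and C3'–C3a') and the C8–C2' link, giving an 8‑ethynylflavan and an o‑iodophenol; (ii) the C2–H bond, back to the C2=C3 enol ether of a 2‑phenyl‑4H‑chromene; (iii) O1 is excised from the pyran ring (C8a–O1 and O1–C2), which contracts it to the five‑membered ring of a 1‑phenylindan‑1‑yl peroxide; (iv) the two phenol oxygens that lie meta to their ring neighbours go back to arene C–H bonds.
- Forward order: 4‑methoxyindan‑1‑one → 6‑oxygenation → 3‑phenylindene → hydroperoxide on the phenyl‑bearing carbon → oxygen insertion with ring expansion (5 → 6) to the 4H‑chromene → flavan → C8 iodide → alkyne → benzofuran ring closed last → deprotection.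
- Enabling feature: in the pyran ring O1 lies between an aromatic carbon (C8a) and a benzylic carbon (C2) that carries phenyl. This is the aryl–O–C(aryl) array left when an aryl carbon migrates from carbon to oxygen in a tertiary benzylic peroxide (the C1–C7a bond of the indane).
- Stereochemistry: the racemic peroxide centre is erased in the ring expansion. The only stereocentre, C2 (S), is then set by catalyst‑controlled asymmetric hydrogenation of the chromene C2=C3 bond and is not touched afterwards.

Key step: step 5

Remark on the chemistry: C2 of the target is (S); the ligand enantiomer that gives this sense in step 6 is chosen by trial.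

**Route**

Step 1
Reactants: 1 4-methoxyindan-1-one
Product: 3 6-hydroxy-4-methoxyindan-1-one, via aryl boronate 2 (not isolated)
Conditions: [Ir(OMe)(cod)]2 (cat.), dtbpy (cat.), B2pin2, THF, 80 °C; then Oxone, acetone–H2O, rt
Reagents that add atoms: potassium peroxymonosulfate (Oxone), [K+].[O-]S(=O)(=O)OO; bis(pinacolato)diboron, CC1(C)OB(OC1(C)C)B1OC(C)(C)C(C)(C)O1 (its atoms stay in 2 only)
Why: Sterically governed Ir‑catalysed C–H borylation takes the only arene C–H without an ortho substituent, C6 (C5 is flanked by OMe, C7 by the ring‑fusion carbon), and ipso‑oxidation of the C–B bond then gives the phenol without touching the ketone.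

Step 2
Reactants: 3 6-hydroxy-4-methoxyindan-1-one
Product: 4 6-(benzyloxy)-4-methoxyindan-1-one
Conditions: BnBr, K2CO3, DMF, rt
Reagents that add atoms: benzyl bromide, BrCc1ccccc1
Why: Williamson ether synthesis on the phenoxide; benzyl is chosen because it tolerates Grignard, peroxide, acylation and Ir/H2 conditions.

Step 3
Reactants: 4 6-(benzyloxy)-4-methoxyindan-1-one
Product: 6 5-(benzyloxy)-7-methoxy-3-phenyl-1H-indene, via tertiary alcohol 5 (not isolated)
Conditions: PhMgBr, THF, 0 °C → rt; aq NH4Cl; then TsOH·H2O (cat.), toluene, 40 °C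
Reagents that add atoms: phenylmagnesium bromide, Br[Mg]c1ccccc1
Why: Grignard 1,2‑addition to the aryl ketone, then E1 dehydration of the tertiary dibenzylic alcohol to the conjugated 3‑arylindene (only C2–H can be lost), which is the substrate for a neutral peroxidation.

Step 4
Reactants: 6 5-(benzyloxy)-7-methoxy-3-phenyl-1H-indene
Product: 8 rac-6-(benzyloxy)-1-hydroperoxy-4-methoxy-1-phenylindane, via silyl peroxide 7 (not isolated)
Conditions: Co(thd)2 (cat.), O2 (1 atm), Et3SiH, ClCH2CH2Cl, rt; then TBAF/AcOH (1:1), THF, 0 °C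
Reagents that add atoms: dioxygen, O=O; triethylsilane, CC[SiH](CC)CC (gives H to C2; its silyl group stays in 7 only)
Why: Mukaiyama–Isayama hydroperoxysilylation: hydrogen‑atom transfer to C2 gives the tertiary dibenzylic radical, which is trapped by O2 and silylated, so the peroxide sits on the phenyl‑bearing carbon under neutral conditions; buffered fluoride frees the hydroperoxide, and the new (racemic) centre is erased in step 5.

Step 5
Reactants: 8 rac-6-(benzyloxy)-1-hydroperoxy-4-methoxy-1-phenylindane
Product: 11 7-(benzyloxy)-5-methoxy-2-phenyl-4H-chromene, via peracetate 9 (not isolated), via ketal acetate 10 (not isolated)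
Conditions: Ac2O, pyridine, DMAP (cat.), CH2Cl2, 0 → 40 °C
Reagents that add atoms: acetic anhydride, CC(=O)OC(C)=O (its acetyl group is carried by 9 and 10 only and is lost again)
Why: Acetylation gives peracetate 9, whose weak O–O bond ionises with a concerted 1,2‑shift of the ring‑fused aryl carbon C7a from C1 to the proximal oxygen (phenonium‑like three‑centre transition state), so that this oxygen is inserted into the C1–C7a bond to give ketal acetate 10, which loses acetic acid through the 2‑phenylchroman‑2‑ylium ion to the phenyl‑conjugated enol ether 11 (only C3–H is available). The closest known reaction type is the Criegee rearrangement of tertiary peresters (ring‑expanding with decalyl peresters, aryl‑migrating with cumyl peresters and in the Hock process). No ring is closed by cyclisation: the six‑membered pyran ring arises from the five‑membered carbocycle by one‑atom ring expansion, so no Baldwin mode applies. No stereocentre is formed; the racemic centre C1 is destroyed, so both enantiomers of 8 converge on achiral 11 and C2 is set only in step 6. The step needs migration of the ring aryl carbon in preference to the free phenyl group and to the C2 methylene: the ring aryl carries an ortho‑alkyl donor (C3a), the ring holds the C1–O bond out of the arene plane so that the π lobe at C7a is already aligned with the breaking O–O bond, and its shift releases the strain of the indane, while a primary alkyl carbon migrates far more slowly than either aryl group. Basic, water‑free conditions keep the new ring closed (no hydrolysis to the open hydroxy ketone) and protect the acid‑labile enol ether.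

Step 6
Reactants: 11 7-(benzyloxy)-5-methoxy-2-phenyl-4H-chromene
Product: 12 (2S)-7-(benzyloxy)-5-methoxy-2-phenylchromane
Conditions: H2 (50 bar), [Ir(cod)(L*)]BArF (1–2 mol %; L* = phosphinooxazoline of the handedness required for (2S)-12), CH2Cl2, rt
Reagents that add atoms: none
Why: Ir‑catalysed asymmetric hydrogenation of a trisubstituted cyclic enol ether without a coordinating group, a catalyst type established for 2‑aryl‑4H‑chromenes; the chiral N,P ligand differentiates the two faces of the C2=C3 bond and sets C2 as (S) by catalyst control, and the benzyl ether is inert.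

Step 7
Reactants: 12 (2S)-7-(benzyloxy)-5-methoxy-2-phenylchromane
Product: 13 (2S)-7-(benzyloxy)-8-iodo-5-methoxy-2-phenylchromane
Conditions: NIS, TFA (5 mol %), MeCN, 0 °C
Reagents that add atoms: N-iodosuccinimide, O=C1CCC(=O)N1I
Why: Electrophilic aromatic iodination of the phloroglucinol‑type ring; C8 (between ring oxygen O1 and 7‑OBn) should be favoured over C6 (wedged between two exocyclic alkoxy groups), as in the C8‑selective halogenation established for 5,7‑di‑O‑benzyl flavan‑3‑ols.

Step 8
Reactants: 13 (2S)-7-(benzyloxy)-8-iodo-5-methoxy-2-phenylchromane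
Product: 15 (2S)-7-(benzyloxy)-8-ethynyl-5-methoxy-2-phenylchromane, via silyl alkyne 14 (not isolated)
Conditions: TMS‑acetylene, PdCl2(PPh3)2 (cat.), CuI (cat.), Et3N–THF, 60 °C; then K2CO3 (cat.), MeOH, rt
Reagents that add atoms: ethynyltrimethylsilane, C#C[Si](C)(C)C
Why: Sonogashira coupling of the aryl iodide with a slim alkyne tolerates the two ortho oxygens, and methanolysis of the C(sp)–Si bond then frees the terminal alkyne.

Step 9
Reactants: 16 3-methoxy-2-methylphenol
Product: 17 triisopropyl(3-methoxy-2-methylphenoxy)silane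
Conditions: TIPSCl, imidazole, DMF, rt
Reagents that add atoms: chlorotriisopropylsilane, CC(C)[Si](Cl)(C(C)C)C(C)C
Why: Silylation of the phenol; the bulky TIPS group is inert to Ir borylation and later shields its own ortho position in step 11.

Step 10
Reactants: 17 triisopropyl(3-methoxy-2-methylphenoxy)silane
Product: 19 3-methoxy-4-methyl-5-[(triisopropylsilyl)oxy]phenol, via aryl boronate 18 (not isolated)
Conditions: [Ir(OMe)(cod)]2 (cat.), dtbpy (cat.), B2pin2, THF, 80 °C; then Oxone, acetone–H2O, rt (short contact)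
Reagents that add atoms: potassium peroxymonosulfate (Oxone), [K+].[O-]S(=O)(=O)OO; bis(pinacolato)diboron, CC1(C)OB(OC1(C)C)B1OC(C)(C)C(C)(C)O1 (its atoms stay in 18 only)
Why: Same sterically governed C–H borylation/oxidation as in step 1: in the 1,2,3‑trisubstituted arene only the C–H para to the methyl group has no ortho substituent, which places the new OH there.

Step 11
Reactants: 19 3-methoxy-4-methyl-5-[(triisopropylsilyl)oxy]phenol
Product: 20 2-iodo-3-methoxy-4-methyl-5-[(triisopropylsilyl)oxy]phenol
Conditions: NIS (1.0 equiv), CH2Cl2, −40 → 0 °C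
Reagents that add atoms: N-iodosuccinimide, O=C1CCC(=O)N1I
Why: Electrophilic ortho‑iodination of the phenol; the C‑methyl group forces the OTIPS group to point toward its other neighbour (buttressing), which shields the site between OH and OTIPS, so iodine should enter between OH and OMe.

Step 12
Reactants: 15 (2S)-7-(benzyloxy)-8-ethynyl-5-methoxy-2-phenylchromane; 20 2-iodo-3-methoxy-4-methyl-5-[(triisopropylsilyl)oxy]phenol
Product: 22 ({2-[(2S)-7-(benzyloxy)-5-methoxy-2-phenylchroman-8-yl]-4-methoxy-5-methyl-1-benzofuran-6-yl}oxy)triisopropylsilane, via alkynylphenol 21 (not isolated)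
Conditions: PdCl2(PPh3)2 (cat.), CuI (cat.), Et3N, DMF, 70 → 90 °C, degassed
Reagents that add atoms: none
Why: Sonogashira coupling followed in the same flask by metal‑promoted 5‑endo‑dig hydroalkoxylation of the o‑alkynylphenol (Castro–Stephens/Larock‑type benzofuran synthesis) forms the C8–C2' link and the furan ring; the flavan 7‑oxygen is benzylated so that only the phenol of 20 can cyclise.

Step 13
Reactants: 22 ({2-[(2S)-7-(benzyloxy)-5-methoxy-2-phenylchroman-8-yl]-4-methoxy-5-methyl-1-benzofuran-6-yl}oxy)triisopropylsilane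
Product: 23 2-[(2S)-7-(benzyloxy)-5-methoxy-2-phenylchroman-8-yl]-4-methoxy-5-methyl-1-benzofuran-6-ol
Conditions: TBAF/AcOH (1:1), THF, 0 °C
Reagents that add atoms: none
Why: Fluoride cleaves the aryl O–Si bond; acetic acid buffers the phenoxide of the electron‑rich benzofuran.

Step 14
Reactants: 23 2-[(2S)-7-(benzyloxy)-5-methoxy-2-phenylchroman-8-yl]-4-methoxy-5-methyl-1-benzofuran-6-ol
Product: 24 (2S)-8-(6-hydroxy-4-methoxy-5-methyl-1-benzofuran-2-yl)-5-methoxy-2-phenylchroman-7-ol
Conditions: H2 (1 atm), 10 % Pd/C, EtOAc–EtOH, rt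
Reagents that add atoms: none
Why: Hydrogenolysis of the benzyl aryl ether under neutral conditions at 1 atm, where the benzofuran C2'=C3' bond and the cyclic benzylic C2–O1 bond should survive.

**Compound list**
1 | 4-methoxyindan-1-one | COc1cccc2c1CCC2=O | starting material
2 | 4-methoxy-6-(pinacolboryl)indan-1-one | COc1cc(B3OC(C)(C)C(C)(C)O3)cc2c1CCC2=O | intermediate (not isolated)
3 | 6-hydroxy-4-methoxyindan-1-one | COc1cc(O)cc2c1CCC2=O | intermediate
4 | 6-(benzyloxy)-4-methoxyindan-1-one | COc1cc(OCc3ccccc3)cc2c1CCC2=O | intermediate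
5 | rac-6-(benzyloxy)-4-methoxy-1-phenylindan-1-ol | COc1cc(OCc3ccccc3)cc2c1CCC2(O)c1ccccc1 | intermediate (not isolated)
6 | 5-(benzyloxy)-7-methoxy-3-phenyl-1H-indene | COc1cc(OCc3ccccc3)cc2c1CC=C2c1ccccc1 | intermediate
7 | rac-{[6-(benzyloxy)-4-methoxy-1-phenylindan-1-yl]peroxy}triethylsilane | COc1cc(OCc3ccccc3)cc2c1CCC2(OO[Si](CC)(CC)CC)c1ccccc1 | intermediate (not isolated)
8 | rac-6-(benzyloxy)-1-hydroperoxy-4-methoxy-1-phenylindane | COc1cc(OCc3ccccc3)cc2c1CCC2(OO)c1ccccc1 | intermediate
9 | rac-6-(benzyloxy)-4-methoxy-1-phenylindan-1-yl peracetate | COc1cc(OCc3ccccc3)cc2c1CCC2(OOC(C)=O)c1ccccc1 | intermediate (not isolated)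
10 | rac-7-(benzyloxy)-5-methoxy-2-phenylchroman-2-yl acetate | COc1cc(OCc3ccccc3)cc2c1CCC(OC(C)=O)(c1ccccc1)O2 | intermediate (not isolated)
11 | 7-(benzyloxy)-5-methoxy-2-phenyl-4H-chromene | COc1cc(OCc3ccccc3)cc2c1CC=C(c1ccccc1)O2 | intermediate
12 | (2S)-7-(benzyloxy)-5-methoxy-2-phenylchromane | COc1cc(OCc3ccccc3)cc2c1CC[C@@H](c1ccccc1)O2 | intermediate
13 | (2S)-7-(benzyloxy)-8-iodo-5-methoxy-2-phenylchromane | COc1cc(OCc3ccccc3)c(I)c2c1CC[C@@H](c1ccccc1)O2 | intermediate
14 | {[(2S)-7-(benzyloxy)-5-methoxy-2-phenylchroman-8-yl]ethynyl}trimethylsilane | COc1cc(OCc3ccccc3)c(C#C[Si](C)(C)C)c2c1CC[C@@H](c1ccccc1)O2 | intermediate (not isolated)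
15 | (2S)-7-(benzyloxy)-8-ethynyl-5-methoxy-2-phenylchromane | COc1cc(OCc3ccccc3)c(C#C)c2c1CC[C@@H](c1ccccc1)O2 | intermediate
16 | 3-methoxy-2-methylphenol | COc1cccc(O)c1C | starting material
17 | triisopropyl(3-methoxy-2-methylphenoxy)silane | COc1cccc(O[Si](C(C)C)(C(C)C)C(C)C)c1C | intermediate
18 | triisopropyl[3-methoxy-2-methyl-5-(pinacolboryl)phenoxy]silane | COc1cc(B2OC(C)(C)C(C)(C)O2)cc(O[Si](C(C)C)(C(C)C)C(C)C)c1C | intermediate (not isolated)
19 | 3-methoxy-4-methyl-5-[(triisopropylsilyl)oxy]phenol | COc1cc(O)cc(O[Si](C(C)C)(C(C)C)C(C)C)c1C | intermediate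
20 | 2-iodo-3-methoxy-4-methyl-5-[(triisopropylsilyl)oxy]phenol | COc1c(I)c(O)cc(O[Si](C(C)C)(C(C)C)C(C)C)c1C | intermediate
21 | 2-{[(2S)-7-(benzyloxy)-5-methoxy-2-phenylchroman-8-yl]ethynyl}-3-methoxy-4-methyl-5-[(triisopropylsilyl)oxy]phenol | COc1cc(OCc3ccccc3)c(C#Cc3c(O)cc(O[Si](C(C)C)(C(C)C)C(C)C)c(C)c3OC)c2c1CC[C@@H](c1ccccc1)O2 | intermediate (not isolated)
22 | ({2-[(2S)-7-(benzyloxy)-5-methoxy-2-phenylchroman-8-yl]-4-methoxy-5-methyl-1-benzofuran-6-yl}oxy)triisopropylsilane | COc1cc(OCc3ccccc3)c(-c3cc4c(OC)c(C)c(O[Si](C(C)C)(C(C)C)C(C)C)cc4o3)c2c1CC[C@@H](c1ccccc1)O2 | intermediate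
23 | 2-[(2S)-7-(benzyloxy)-5-methoxy-2-phenylchroman-8-yl]-4-methoxy-5-methyl-1-benzofuran-6-ol | COc1cc(OCc3ccccc3)c(-c3cc4c(OC)c(C)c(O)cc4o3)c2c1CC[C@@H](c1ccccc1)O2 | intermediate
24 | (2S)-8-(6-hydroxy-4-methoxy-5-methyl-1-benzofuran-2-yl)-5-methoxy-2-phenylchroman-7-ol | COc1cc(O)c(-c2cc3c(OC)c(C)c(O)cc3o2)c2c1CC[C@@H](c1ccccc1)O2 | target

**Step count and risks**
Total step count: 14. Longest linear sequence: 11 (steps 1–8, then 12–14).

Steps most likely to fail:

1. Step 5. The exocyclic phenyl group may migrate in competition with the ring aryl carbon (which after work‑up only returns ketone 4), or the enol ether may disproportionate if acid builds up during loss of acetic acid. Fallback, setting out from 4 and returning at 11: Baeyer–Villiger oxidation (mCPBA, cat. TFA, CH2Cl2), in which the aryl carbon competes only with a primary alkyl carbon, should give 7-(benzyloxy)-5-methoxychroman-2-one F1. O‑Phosphorylation of its potassium enolate (KHMDS, (PhO)2P(O)Cl, THF–HMPA, −78 °C) should give the ketene acetal phosphate 7-(benzyloxy)-5-methoxy-4H-chromen-2-yl diphenyl phosphate F2. Suzuki–Miyaura coupling of F2 with phenylboronic acid (Pd(PPh3)4, K3PO4, dioxane–H2O, 80 °C) rejoins the route at 11.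

2. Step 6. Facial discrimination may be insufficient on this substitution pattern, or the acidic iridium hydride may trigger isomerisation or disproportionation of the enol ether before hydrogen is delivered. Fallback, setting out from 11 and returning at 12: hydrolysis of the enol ether (cat. HCl, THF–H2O) should give 3-[4-(benzyloxy)-2-hydroxy-6-methoxyphenyl]-1-phenylpropan-1-one F3. Noyori transfer hydrogenation (RuCl[(R,R)-TsDPEN](p-cymene), HCO2H/Et3N) should give (1R)-3-[4-(benzyloxy)-2-hydroxy-6-methoxyphenyl]-1-phenylpropan-1-ol F4. Mitsunobu etherification (PPh3, DIAD, THF, 0 °C) closes the pyran ring with inversion to the (S)‑flavan 12.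

3. Step 11. Iodination may take the other ortho position of the phenol or go on to the di‑iodide if steric shielding by the silyl group is not decisive. Fallback, setting out from 19 and returning at 20: MOM protection (MOMCl, iPr2NEt, CH2Cl2) should give triisopropyl[3-methoxy-5-(methoxymethoxy)-2-methylphenoxy]silane F5. Directed ortho‑metalation between the OMOM and OMe groups (n‑BuLi, THF, 0 °C; the TIPS ether blocks the other site) and an iodine quench should give triisopropyl[4-iodo-3-methoxy-5-(methoxymethoxy)-2-methylphenoxy]silane F6. Mild acid (cat. HCl, MeOH, rt) removes the MOM group to give 20.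

Further compounds
F1 | step 5 | 7-(benzyloxy)-5-methoxychroman-2-one | COc1cc(OCc3ccccc3)cc2c1CCC(=O)O2
F2 | step 5 | 7-(benzyloxy)-5-methoxy-4H-chromen-2-yl diphenyl phosphate | COc1cc(OCc3ccccc3)cc2c1CC=C(OP(=O)(Oc1ccccc1)Oc1ccccc1)O2
F3 | step 6 | 3-[4-(benzyloxy)-2-hydroxy-6-methoxyphenyl]-1-phenylpropan-1-one | COc1cc(OCc2ccccc2)cc(O)c1CCC(=O)c1ccccc1
F4 | step 6 | (1R)-3-[4-(benzyloxy)-2-hydroxy-6-methoxyphenyl]-1-phenylpropan-1-ol | COc1cc(OCc2ccccc2)cc(O)c1CC[C@@H](O)c1ccccc1
F5 | step 11 | triisopropyl[3-methoxy-5-(methoxymethoxy)-2-methylphenoxy]silane | COCOc1cc(OC)c(C)c(O[Si](C(C)C)(C(C)C)C(C)C)c1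
F6 | step 11 | triisopropyl[4-iodo-3-methoxy-5-(methoxymethoxy)-2-methylphenoxy]silane | COCOc1cc(O[Si](C(C)C)(C(C)C)C(C)C)c(C)c(OC)c1I
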